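| setting | dusk | winter | midnight | flask |
|---|---|---|---|---|
| L | 0.56 M | 0.88 M | 0.40 M | 0.40 M |
| D | 0.24 M | 0.24 M | 0.12 M | 0.240 M |
| X | 0.040 M | 0.040 M | 0.040 M | 0.0400 M |
| remark | run made earlier | run made earlier | run made earlier |  |
| time |  |  |  | 5.0 d |

| run | time / d | L / % | Z / % |
|---|---|---|---|
| dusk | 0.500 | 57.8 | 29.5 |
| dusk | 1.25 | 56.9 | 28.9 |
| dusk | 2.50 | 58.2 | 30.8 |
| dusk | 4.00 | 57.3 | 29.9 |
| winter | 0.333 | 70.9 | 18.8 |
| winter | 0.833 | 72.9 | 18.8 |
| winter | 1.67 | 70.8 | 18.4 |
| winter | 4.00 | 74.2 | 20.3 |
| midnight | 1.04 | 69.8 | 14.4 |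
| midnight | 2.08 | 71.3 | 15.5 |
| midnight | 3.00 | 71.8 | 17.0 |
| midnight | 4.00 | 70.6 | 17.6 |

(readings scatter by 1 percentage point)

- the reaction counts as stopped when no species that holds the L changes by six tenths of a point or more over the second half of the time

1. why nothing more happens at 5.0 d, or that something still does (forward and back rates have come level / all of L has reacted / it is still moving / D has run out first)
2. share of the L used up at 5.0 d
3. Z at 5.0 d, in percent of the L charged

The meeting began with the constants: X was charged at 0.040 M in the dusk run, at 0.040 M in winter and at 0.040 M at midnight, and it stands at 0.0400 M in the flask. The first speaker noted that L used matched D charged, 0.239 M against 0.24 M at dusk, so she called D the limiting reagent of these runs. The second averaged the Z readings of each run, taking them as scatter about a level, though she granted that the midnight readings climb from 14.4% to 17.6%: 0.167 M at dusk, 0.168 M in winter, 0.0645 M at midnight. Per D charged, that gave 0.696 at dusk but 0.538 at midnight, a ratio that moves. Per D beyond X, it gave 0.835 and 0.806.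

My own reckoning carries s, the Z formed per D charged beyond X, c(Z) = s·(c(D) − c(X)), pooled over the dusk, winter and midnight runs as 0.831. For the flask s gives 41.6% of Z, and D over L gives 60.0% of L used.

The forecast, on the grounds that L and D “react 1:1 and stop when D is gone”, said D has run out first, with 60% used (58% to 62%) and Z at 42% (38% to 44.5%). My figure for Z lies slightly lower.

The flask gives: D has run out first, 60.0% used, Z 42.0%.

    E ⇌ Z (K = 5.25, k = 0.00246 s⁻¹)
    L + D → E + J (k = 0.00141 M⁻¹ s⁻¹)
    E + X → Q (k = 0.00499 M⁻¹ s⁻¹)

At 5.00 d the flask holds 0% of its D and 0% of its X, and s·(c(D) − c(X)) stands at 41.6% beside the 42.0% of Z. The Q there, 10.0% of the L charged, amounts to 0.0400 M, the charge of X. Now take the neighbouring flask with 0.14 M of D, its other charges and its time as in the flask. The same s gives 20.8% of Z, and D over L gives 35.0% of L used. That neighbour holds 21.0% of Z, with 35.0% of its L used.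

The earlier runs and the new flask are calculated from invented constants, noise included.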